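Numbering: lactone ring O1, C2 to C6; side chain C1' to C10' outward from C6. Everything rests on the C7'–C8' bond, made by a boron aldol reaction between methyl ketone 19, which already carries the Z-alkenyl dihydropyranone and a PMB ether at C4', and 3-phenylpropanal. In one operation the step joins the two halves and sets C8' by 1,5-anti induction from the C4' ether oxygen across the C6' carbonyl. That carbonyl, one oxidation level above the target, is then spent in an Evans–Tishchenko reduction with acetaldehyde, which sets C6' anti to C8' and leaves the acetate on the C8' oxygen. Ketone 19 comes from (S)-epichlorohydrin and an ynal hetero-Diels–Alder reaction.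

Key step: step 9

Assumption: in step 6 the (1S,2R) enantiomer of the chromium catalyst is taken to direct the diene to the Si face of the alkynyl aldehyde; should the sense be the opposite one, the (1R,2S) complex is used and nothing else changes.

Step 1
Reactants: 1 (S)-epichlorohydrin; 2 isopropenylmagnesium bromide
Product: 3 (S)-1-chloro-4-methylpent-4-en-2-ol
Conditions: CuI (10 mol%), THF, −40 to −20 °C
Reagents that add atoms: isopropenylmagnesium bromide, CC(=C)[Mg]Br
Why: Copper-catalysed Grignard opening of the epoxide at its unsubstituted ring carbon (SN2) is faster than chloride displacement at low temperature; the carbinol carbon of 1 is not touched and becomes C4' of the target.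

Step 2
Reactants: 3 (S)-1-chloro-4-methylpent-4-en-2-ol; 4 lithium acetylide–ethylenediamine complex
Product: 6 (S)-2-methylhept-1-en-6-yn-4-ol, via epoxide 5 (not isolated)
Conditions: LiC≡CH·H2NCH2CH2NH2 (3 equiv), DMSO, 0 °C to rt
Reagents that add atoms: lithium acetylide–ethylenediamine complex, [Li]C#C.NCCN
Why: One equivalent of acetylide acts as base and closes the chlorohydrin to epoxide 5 (intramolecular Williamson reaction), and a second opens 5 at its terminal carbon (SN2 alkynylation of an epoxide); the C–O bond of the stereocenter is never broken, so its configuration is kept.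

Step 3
Reactants: 6 (S)-2-methylhept-1-en-6-yn-4-ol; 7 4-methoxybenzyl chloride
Product: 9 (S)-1-methoxy-4-{[(2-methylhept-1-en-6-yn-4-yl)oxy]methyl}benzene, via sodium alkoxide 8 (not isolated)
Conditions: NaH (1.1 equiv), Bu4NI (cat.), THF/DMF, 0 °C to rt
Reagents that add atoms: 4-methoxybenzyl chloride, COc1ccc(CCl)cc1
Why: Williamson etherification of the alkoxide, which forms in preference to the acetylide with a slight excess of NaH; the benzyl-type ether is the group that later transmits 1,5-induction, and the stereocenter is untouched.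

Step 4
Reactants: 9 (S)-1-methoxy-4-{[(2-methylhept-1-en-6-yn-4-yl)oxy]methyl}benzene; 10 N,N-dimethylformamide
Product: 12 (S)-5-[(4-methoxybenzyl)oxy]-7-methyloct-7-en-2-ynal, via alkynyllithium 11 (not isolated)
Conditions: n-BuLi, THF, −78 °C; DMF, −78 to 0 °C; inverse quench into cold aq. KH2PO4
Reagents that add atoms: N,N-dimethylformamide, CN(C)C=O
Why: Formylation of a lithium acetylide with DMF; the buffered inverse quench releases the alkynyl aldehyde from the hemiaminal salt without conjugate addition of dimethylamine.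

Step 5
Reactants: 12 (S)-5-[(4-methoxybenzyl)oxy]-7-methyloct-7-en-2-ynal
Product: 14 (R)-5-[(4-methoxybenzyl)oxy]-7-oxooct-2-ynal, via ozonide 13 (not isolated)
Conditions: O3, CH2Cl2, −78 °C, Sudan Red 7B as end-point indicator; then Me2S, −78 °C to rt
Reagents that add atoms: ozone, [O-][O+]=O
Why: Ozonolysis with reductive work-up: the electron-rich 1,1-disubstituted alkene reacts far faster than the electron-poor conjugated alkyne or the anisyl ring, and unveils the methyl ketone (C6', C7') only after the last organolithium step; the descriptor changes from S to R by priority only.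

Step 6
Reactants: 14 (R)-5-[(4-methoxybenzyl)oxy]-7-oxooct-2-ynal; 15 (E)-1-methoxybuta-1,3-diene
Product: 16 (2R,6S)-2-methoxy-6-{(4R)-4-[(4-methoxybenzyl)oxy]-6-oxohept-1-yn-1-yl}-5,6-dihydro-2H-pyran
Conditions: 15 (2 equiv), [CrCl(L)] (3 mol%; C27H29ClCrNO2, L = doubly deprotonated Schiff base of (1S,2R)-1-aminoindan-2-ol and 3-(1-adamantyl)-2-hydroxy-5-methylbenzaldehyde), 4 Å molecular sieves, neat, rt
Reagents that add atoms: (E)-1-methoxybuta-1,3-diene, CO/C=C/C=C
Why: Catalytic asymmetric hetero-Diels–Alder reaction: the chiral trivalent chromium Lewis acid activates only the aldehyde (the ketone is inert) and the diene adds endo to its Si face, which sets C6 as S under catalyst control; the cis acetal center at C2 is formed as well and is removed in step 7.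

Step 7
Reactants: 16 (2R,6S)-2-methoxy-6-{(4R)-4-[(4-methoxybenzyl)oxy]-6-oxohept-1-yn-1-yl}-5,6-dihydro-2H-pyran
Product: 18 (S)-6-{(4R)-4-[(4-methoxybenzyl)oxy]-6-oxohept-1-yn-1-yl}-5,6-dihydro-2H-pyran-2-one, via lactol 17 (not isolated)
Conditions: CrO3, H2SO4, H2O (Jones reagent), acetone, 0 °C
Reagents that add atoms: water, O
Why: The aqueous acid hydrolyses the allylic methyl acetal to lactol 17, and Jones oxidation takes the lactol on to the conjugated lactone in the same flask; C6 is untouched and the acetal stereocenter disappears.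

Step 8
Reactants: 18 (S)-6-{(4R)-4-[(4-methoxybenzyl)oxy]-6-oxohept-1-yn-1-yl}-5,6-dihydro-2H-pyran-2-one
Product: 19 (S)-6-{(1Z,4R)-4-[(4-methoxybenzyl)oxy]-6-oxohept-1-en-1-yl}-5,6-dihydro-2H-pyran-2-one
Conditions: H2 (1 atm), Pd/CaCO3 poisoned with Pb(OAc)2 (Lindlar catalyst), quinoline, EtOAc, rt, stopped after one equivalent of H2
Reagents that add atoms: none
Why: Lindlar semihydrogenation: syn delivery of H2 on the poisoned palladium surface gives the Z-alkene C1'=C2', and the alkyne binds more strongly than the conjugated ring alkene, so the latter should survive if the uptake is monitored.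

Step 9
Reactants: 19 (S)-6-{(1Z,4R)-4-[(4-methoxybenzyl)oxy]-6-oxohept-1-en-1-yl}-5,6-dihydro-2H-pyran-2-one; 20 3-phenylpropanal
Product: 23 (S)-6-{(1Z,4R,8R)-8-hydroxy-4-[(4-methoxybenzyl)oxy]-6-oxo-10-phenyldec-1-en-1-yl}-5,6-dihydro-2H-pyran-2-one, via boron enolate 21 (not isolated), via boron aldolate 22 (not isolated)
Conditions: Bu2BOTf, i-Pr2NEt, Et2O, −78 °C; then 20, −78 °C; MeOH, pH 7 buffer (KH2PO4/K2HPO4), H2O2, 0 °C
Reagents that add atoms: 3-phenylpropanal, O=CCCc1ccccc1
Why: Bu2BOTf and i-Pr2NEt enolize the C6' ketone on its methyl side to the less substituted dibutylboron enolate 21, whose C7' carbon adds to the formyl carbon of 20 (the future C8') through a cyclic six-membered boat-like transition state to give boron aldolate 22, which the oxidative work-up cleaves. The closest known reaction type is the 1,5-anti boron aldol reaction of beta-alkoxy methyl ketones with aldehydes. No ring is closed. The one new stereocenter, C8', is set R by 1,5-anti induction from C4': in the favoured transition state the PMB ether oxygen accepts a hydrogen bond from the formyl C–H, which fixes the aldehyde face. The step needs regioselective enolization (C7' methyl over C5' methylene, secured by kinetic conditions with a hindered amine), chemoselectivity over the lactone (which has no enolizable alpha hydrogen and only weakly acidic gamma hydrogens at C5), and no beta-elimination of the PMB ether (secured by −78 °C). Diethyl ether as solvent and a benzyl-type ether at C4' are what this induction requires, which is why a PMB and not a silyl group is carried.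

Step 10
Reactants: 23 (S)-6-{(1Z,4R,8R)-8-hydroxy-4-[(4-methoxybenzyl)oxy]-6-oxo-10-phenyldec-1-en-1-yl}-5,6-dihydro-2H-pyran-2-one; 24 acetaldehyde
Product: 26 (S)-6-{(1Z,4R,6R,8R)-8-acetoxy-6-hydroxy-4-[(4-methoxybenzyl)oxy]-10-phenyldec-1-en-1-yl}-5,6-dihydro-2H-pyran-2-one, via hemiacetal 25 (not isolated)
Conditions: SmI2 (0.3 equiv) premixed with 24 (10 equiv), THF, −10 °C; then 23, −10 °C
Reagents that add atoms: acetaldehyde, CC=O
Why: Evans–Tishchenko reduction: the trivalent samarium catalyst formed from SmI2 and acetaldehyde ties the C8' hydroxyl to acetaldehyde as hemiacetal 25, whose hydride is delivered intramolecularly to the C6' ketone through a chair-like bicyclic transition state, which sets C6' as R (anti to C8') and leaves the acetyl group on the C8' oxygen alone.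

Step 11
Reactants: 26 (S)-6-{(1Z,4R,6R,8R)-8-acetoxy-6-hydroxy-4-[(4-methoxybenzyl)oxy]-10-phenyldec-1-en-1-yl}-5,6-dihydro-2H-pyran-2-one
Product: 27 (S)-6-[(1Z,4R,6R,8R)-8-acetoxy-4,6-dihydroxy-10-phenyldec-1-en-1-yl]-5,6-dihydro-2H-pyran-2-one
Conditions: DDQ, CH2Cl2/pH 7 buffer (KH2PO4/K2HPO4) 10:1, 0 °C
Reagents that add atoms: none
Why: Oxidative cleavage of the PMB ether by DDQ (hydride abstraction, then hydrolysis of the oxocarbenium ion) is neutral and should leave the acetate, both alkenes and the lactone alone; the wet buffered medium suppresses anisylidene acetal formation with the C6' hydroxyl and acetyl migration.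

Compound list
1 | (S)-epichlorohydrin | ClC[C@@H]1CO1 | starting material
2 | isopropenylmagnesium bromide | CC(=C)[Mg]Br | starting material
3 | (S)-1-chloro-4-methylpent-4-en-2-ol | CC(=C)C[C@H](O)CCl | intermediate
4 | lithium acetylide–ethylenediamine complex | [Li]C#C.NCCN | starting material
5 | (S)-2-(2-methylprop-2-en-1-yl)oxirane (epoxide, not isolated) | CC(=C)C[C@H]1CO1 | intermediate
6 | (S)-2-methylhept-1-en-6-yn-4-ol | CC(=C)C[C@H](O)CC#C | intermediate
7 | 4-methoxybenzyl chloride | COc1ccc(CCl)cc1 | starting material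
8 | sodium (S)-2-methylhept-1-en-6-yn-4-olate (not isolated) | CC(=C)C[C@H]([O-])CC#C.[Na+] | intermediate
9 | (S)-1-methoxy-4-{[(2-methylhept-1-en-6-yn-4-yl)oxy]methyl}benzene | CC(=C)C[C@H](OCc1ccc(OC)cc1)CC#C | intermediate
10 | N,N-dimethylformamide | CN(C)C=O | starting material
11 | alkynyllithium of 9 (not isolated) | CC(=C)C[C@H](OCc1ccc(OC)cc1)CC#C[Li] | intermediate
12 | (S)-5-[(4-methoxybenzyl)oxy]-7-methyloct-7-en-2-ynal | CC(=C)C[C@H](OCc1ccc(OC)cc1)CC#CC=O | intermediate
13 | ozonide of 12, a 3-methyl-1,2,4-trioxolane, either configuration at the ring carbon (not isolated) | CC1(C[C@H](OCc2ccc(OC)cc2)CC#CC=O)OCOO1 | intermediate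
14 | (R)-5-[(4-methoxybenzyl)oxy]-7-oxooct-2-ynal | CC(=O)C[C@H](OCc1ccc(OC)cc1)CC#CC=O | intermediate
15 | (E)-1-methoxybuta-1,3-diene | CO/C=C/C=C | starting material
16 | (2R,6S)-2-methoxy-6-{(4R)-4-[(4-methoxybenzyl)oxy]-6-oxohept-1-yn-1-yl}-5,6-dihydro-2H-pyran (2,6-cis) | CC(=O)C[C@H](OCc1ccc(OC)cc1)CC#C[C@@H]1CC=C[C@H](OC)O1 | intermediate
17 | (6S)-6-{(4R)-4-[(4-methoxybenzyl)oxy]-6-oxohept-1-yn-1-yl}-5,6-dihydro-2H-pyran-2-ol, both anomers (lactol, not isolated) | CC(=O)C[C@H](OCc1ccc(OC)cc1)CC#C[C@@H]1CC=CC(O)O1 | intermediate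
18 | (S)-6-{(4R)-4-[(4-methoxybenzyl)oxy]-6-oxohept-1-yn-1-yl}-5,6-dihydro-2H-pyran-2-one | CC(=O)C[C@H](OCc1ccc(OC)cc1)CC#C[C@@H]1CC=CC(=O)O1 | intermediate
19 | (S)-6-{(1Z,4R)-4-[(4-methoxybenzyl)oxy]-6-oxohept-1-en-1-yl}-5,6-dihydro-2H-pyran-2-one | CC(=O)C[C@H](OCc1ccc(OC)cc1)C/C=C\[C@@H]1CC=CC(=O)O1 | intermediate
20 | 3-phenylpropanal | O=CCCc1ccccc1 | starting material
21 | dibutylboron enolate of 19, boron on the C6' oxygen, C6'=C7' double bond (not isolated) | C=C(OB(CCCC)CCCC)C[C@H](OCc1ccc(OC)cc1)C/C=C\[C@@H]1CC=CC(=O)O1 | intermediate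
22 | dibutylboron aldolate, Bu2B on the C8' oxygen of 23 (not isolated) | CCCCB(CCCC)O[C@H](CCc1ccccc1)CC(=O)C[C@H](OCc1ccc(OC)cc1)C/C=C\[C@@H]1CC=CC(=O)O1 | intermediate
23 | (S)-6-{(1Z,4R,8R)-8-hydroxy-4-[(4-methoxybenzyl)oxy]-6-oxo-10-phenyldec-1-en-1-yl}-5,6-dihydro-2H-pyran-2-one | O[C@H](CCc1ccccc1)CC(=O)C[C@H](OCc1ccc(OC)cc1)C/C=C\[C@@H]1CC=CC(=O)O1 | intermediate
24 | acetaldehyde | CC=O | starting material
25 | acetaldehyde hemiacetal on the C8' oxygen of 23, either configuration at the hemiacetal carbon, samarium-bound in the flask (not isolated) | CC(O)O[C@H](CCc1ccccc1)CC(=O)C[C@H](OCc1ccc(OC)cc1)C/C=C\[C@@H]1CC=CC(=O)O1 | intermediate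
26 | (S)-6-{(1Z,4R,6R,8R)-8-acetoxy-6-hydroxy-4-[(4-methoxybenzyl)oxy]-10-phenyldec-1-en-1-yl}-5,6-dihydro-2H-pyran-2-one | CC(=O)O[C@H](CCc1ccccc1)C[C@H](O)C[C@H](OCc1ccc(OC)cc1)C/C=C\[C@@H]1CC=CC(=O)O1 | intermediate
27 | (S)-6-[(1Z,4R,6R,8R)-8-acetoxy-4,6-dihydroxy-10-phenyldec-1-en-1-yl]-5,6-dihydro-2H-pyran-2-one | CC(=O)O[C@H](CCc1ccccc1)C[C@H](O)C[C@H](O)C/C=C\[C@@H]1CC=CC(=O)O1 | target

Total step count: 11
Longest linear sequence: 11 steps, from 1 to 27.

Steps most likely to fail

Step 9. The process at risk is gamma-deprotonation and ring opening of the dihydropyranone while the ketone is being enolized, or erosion of the 1,5-anti facial selectivity. The fallback keeps the lactone carbonyl masked as its methyl acetal until after the aldol reaction and the reduction. It sets out from 16. Semihydrogenation over Pd/CaCO3 poisoned with Pb(OAc)2 should give the Z-alkenyl keto acetal F1. Enolization with (c-Hex)2BCl and Et3N in Et2O and addition to 20 should give the 1,5-anti aldol F2. Evans–Tishchenko reduction with 24 should give the C8' acetate F3. PPTS in wet acetone should hydrolyse the acetal to lactol F4. MnO2 in CH2Cl2, which oxidises the allylic lactol but not the saturated C6' alcohol, should then give 26, where the route is rejoined.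

Step 6. The process at risk is low or reversed facial selectivity of the cycloaddition with an alkynyl aldehyde, or polymerisation of the diene. The fallback builds the ring by allylation and ring-closing metathesis and sets out from 14. Brown allylation with (−)-Ipc2B(allyl), made from (−)-Ipc2BOMe and allylmagnesium bromide (Et2O, −100 °C), adds to the Si face of the formyl group and should react far faster there than at the methyl ketone, giving the (S)-propargylic homoallylic alcohol F5. Acryloyl chloride, Et3N and DMAP should give the acrylate F6. Ring-closing metathesis with RuCl2(PCy3)2(=CHPh) (first-generation Grubbs catalyst) in CH2Cl2 should close the dihydropyranone and rejoin the route at 18.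

Step 10. The process at risk is single-electron reduction of the conjugated lactone by divalent samarium, retro-aldol cleavage, or acetyl migration from the C8' to the C6' oxygen. The fallback separates reduction and acetylation and sets out from 23. Evans–Saksena reduction with Me4NBH(OAc)3 in MeCN/AcOH at −30 °C, directed by the C8' hydroxyl, should give the 6,8-anti diol F7. DDQ under anhydrous conditions (CH2Cl2, 4 Å molecular sieves) should turn the PMB ether into the 4-methoxybenzylidene acetal F8, which bridges the syn-related C4' and C6' oxygens and leaves only the C8' hydroxyl free. Ac2O and pyridine should give the acetate F9. Aqueous acetic acid in THF should remove the acetal and give 27 directly, so that step 11 is no longer needed.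

Further compounds
F1 | step 9 | (2R,6S)-2-methoxy-6-{(1Z,4R)-4-[(4-methoxybenzyl)oxy]-6-oxohept-1-en-1-yl}-5,6-dihydro-2H-pyran | CC(=O)C[C@H](OCc1ccc(OC)cc1)C/C=C\[C@@H]1CC=C[C@H](OC)O1
F2 | step 9 | (2R,6S)-6-{(1Z,4R,8R)-8-hydroxy-4-[(4-methoxybenzyl)oxy]-6-oxo-10-phenyldec-1-en-1-yl}-2-methoxy-5,6-dihydro-2H-pyran | O[C@H](CCc1ccccc1)CC(=O)C[C@H](OCc1ccc(OC)cc1)C/C=C\[C@@H]1CC=C[C@H](OC)O1
F3 | step 9 | (2R,6S)-6-{(1Z,4R,6R,8R)-8-acetoxy-6-hydroxy-4-[(4-methoxybenzyl)oxy]-10-phenyldec-1-en-1-yl}-2-methoxy-5,6-dihydro-2H-pyran | CC(=O)O[C@H](CCc1ccccc1)C[C@H](O)C[C@H](OCc1ccc(OC)cc1)C/C=C\[C@@H]1CC=C[C@H](OC)O1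
F4 | step 9 | (6S)-6-{(1Z,4R,6R,8R)-8-acetoxy-6-hydroxy-4-[(4-methoxybenzyl)oxy]-10-phenyldec-1-en-1-yl}-5,6-dihydro-2H-pyran-2-ol, both anomers | CC(=O)O[C@H](CCc1ccccc1)C[C@H](O)C[C@H](OCc1ccc(OC)cc1)C/C=C\[C@@H]1CC=CC(O)O1
F5 | step 6 | (4R,8S)-8-hydroxy-4-[(4-methoxybenzyl)oxy]undec-10-en-6-yn-2-one | CC(=O)C[C@H](OCc1ccc(OC)cc1)CC#C[C@@H](O)CC=C
F6 | step 6 | (4S,8R)-8-[(4-methoxybenzyl)oxy]-10-oxoundec-1-en-5-yn-4-yl prop-2-enoate | CC(=O)C[C@H](OCc1ccc(OC)cc1)CC#C[C@@H](OC(=O)C=C)CC=C
F7 | step 10 | (S)-6-{(1Z,4R,6S,8R)-6,8-dihydroxy-4-[(4-methoxybenzyl)oxy]-10-phenyldec-1-en-1-yl}-5,6-dihydro-2H-pyran-2-one | O[C@H](CCc1ccccc1)C[C@H](O)C[C@H](OCc1ccc(OC)cc1)C/C=C\[C@@H]1CC=CC(=O)O1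
F8 | step 10 | 4-methoxybenzylidene acetal of F7 across the C4' and C6' oxygens (all-cis 2,4,6-trisubstituted 1,3-dioxane), C8' hydroxyl free | O[C@H](CCc1ccccc1)C[C@H]1C[C@@H](C/C=C\[C@@H]2CC=CC(=O)O2)O[C@@H](c2ccc(OC)cc2)O1
F9 | step 10 | C8' acetate of F8 | CC(=O)O[C@H](CCc1ccccc1)C[C@H]1C[C@@H](C/C=C\[C@@H]2CC=CC(=O)O2)O[C@@H](c2ccc(OC)cc2)O1
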